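# Proposed synthesis of 8-hydroxyluteolin 7-sulfate by a Moore ring expansion that builds ring A on a 4-pyranone

## Analysis of the target

The target is a flavone, a benzo ring A fused to a 4-pyranone ring C that carries a catechol ring B at C2, and it has no stereocenter, so the problem is one of substitution pattern and chemoselectivity only. Ring A is fully substituted except at C6: it carries 5-OH, a hydrogen sulfate on O7, 8-OH, and the fusion atoms C4a and C8a. The sensitive groups are the aryl sulfate monoester (solvolysed by acid, best made late), the 5,8-dihydroxy pair (a para-hydroquinone that oxidises to the 5,8-quinone, especially as its anion) and the catechol of ring B. The difficulty is twofold: building a benzene ring with three contiguous oxygens plus the ring oxygen, and then sulfating O7 alone among five phenolic oxygens. The strategy rests on the fact that O5 and O8 are para to each other, O7 is an alkoxy-type neighbour of C8 and C6 bears hydrogen, which is the pattern a 3-alkoxy-4-hydroxycyclobut-2-enone delivers on ring expansion: its carbonyl carbon becomes C5, its C2–H becomes C6–H, its alkoxy carbon becomes C7 and its carbinol carbon becomes C8. C8a and C4a can then be C2 and C3 of a preformed 2-aryl-4-pyranone, so rings B and C are in place before ring A is made. After ring expansion the three A-ring oxygens are already distinct: O7 is an ether, 5-OH is chelated to the C4 carbonyl, and 8-OH is an ordinary phenol.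

## Retrosynthetic reasoning

Target 20 from 19: the last bonds cut are the three benzyl–oxygen bonds (O8, O3', O4') and the pyridinium counter-ion. Benzyl ethers are chosen for every oxygen that must be free at the end because hydrogenolysis is one of the few global deprotections an aryl sulfate monoester tolerates. The sulfate therefore goes on before the benzyl groups come off.

19 from 18: the O7–S bond is cut. Sulfation is only selective if O7 is the sole reactive phenol, so 18 has O8, O3' and O4' benzylated. The 5-OH may stay free because its hydrogen bond to the C4 carbonyl makes it inert to a sulfur trioxide–amine complex under mild conditions.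

18 from 17 and 17 from 16: the O7–allyl bond and the O8–benzyl bond are cut. In 16 the 8-OH is a normal phenol while the 5-OH is chelated, so one equivalent of a benzyl halide with a carbonate base should alkylate O8 alone. The O7 group must survive an organolithium, 110 °C and carbonate, and must leave in the presence of three benzyl ethers without an oxidant. An allyl ether, removed by zerovalent palladium, meets this. A 4-methoxybenzyl ether was considered and rejected for two reasons. On the cyclobutenedione it would be the ester of a strongly acidic vinylogous acid, hence an alkylating agent unlikely to survive the acid-mediated step that makes the dione. Its oxidative removal would also threaten ring A of 17, which is a para-alkoxyphenol.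

16 from 13: this is the key disconnection. The C4a–C5 bond is cut and ring A is unravelled through dienone 15 and dienylketene 14 back to the cyclobutenone 13. Cutting here turns a tetra-oxygenated benzene into a four-membered ring whose substituents are already in the right order. The forward reaction has to open the cyclobutenone with the hydroxyl rotating outward, close the ketene carbon onto C3 of the pyranone, and tautomerise to the hydroquinone without oxidation.

13 from 11 and 5: the bond between C6 of the pyranone and the carbinol carbon is cut, giving the 6-lithiopyranone 12 and the allyl semisquarate 5. A semisquarate, not a squarate diester, is required because C6 of the target carries hydrogen. The forward step needs metalation of 11 next to the ring oxygen and addition of 12 to the carbonyl of 5 that is flanked by the allyloxy-bearing carbon. That carbonyl is the ketone-like one; the other is a vinylogous ester carbonyl and is less electrophilic. This choice places the alkoxy group next to the carbinol, which is what puts O7 next to O8.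

5 from 3, and 3 from 1 and 2: the semisquarate comes from the diallyl squarate 3 by mono-reduction to 4 and acid-induced loss of one allyloxy group. 3 comes from squaric acid 1 and two equivalents of allyl alcohol 2 by double esterification.

11 from 9, and 9 from 6 and 7: the pyranone C2=C3 double bond is traced back to the dihydropyranone 9 (dehydrogenation through selenide 10). Ring C of 9 is cut across O1–C2 and C3–C4 into aldehyde 6 and diene 7, joined through cycloadduct 8. This brings ring B in as a commercial aldehyde already carrying its two benzyl ethers.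

## Alternatives that were turned down

Alternative 1: Ring C is disconnected at O1–C8a, C4–C4a and O1–C2. In the forward direction 3-[3,4-bis(benzyloxy)phenyl]prop-2-ynoic acid A1 and the aryne released by CsF from 5-(allyloxy)-3-(benzyloxy)-2-(trimethylsilyl)phenyl trifluoromethanesulfonate A2 would combine. The aryne inserts into the acyl–oxygen bond of the acid and the resulting phenoxide closes onto the ynone, giving 7-(allyloxy)-5-(benzyloxy)-2-[3,4-bis(benzyloxy)phenyl]-4H-chromen-4-one A3.
- For it: the step is convergent, forms three bonds under mild fluoride conditions, involves no oxidation-prone hydroquinone, and the alkoxy group next to the aryne directs the insertion the right way. On convergence and mildness it is stronger than the chosen route.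
- Against it: A3 has hydrogen at C8. The C8 oxygen would have to be introduced afterwards on a 5,7-dioxygenated flavone in which C6 and C8 are both activated and not reliably distinguished, costing at least three further steps with an open regiochemical question. A2 itself needs a differentially protected phloroglucinol with ortho silyl and triflate groups, several steps from commercial material.
- Comparison: the chosen strategy forms ring A with all three oxygens present and distinct, which removes the late C–H oxidation altogether.

Alternative 2: Ring A is disconnected at C5–C6, C7–C8 and C8–C8a (Dötz benzannulation). The Fischer carbene complex (CO)5Cr=C(OCH2Ph)(6-aryl-4-oxo-4H-pyran-3-yl) A4 (zerovalent chromium, carbene carbon on C3 of the pyranone), (ethynyloxy)triisopropylsilane A5 and one CO ligand would combine on heating to give 5-(benzyloxy)-2-[3,4-bis(benzyloxy)phenyl]-8-hydroxy-7-(triisopropylsilyloxy)-4H-chromen-4-one A6.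
- For it: all three A-ring oxygens emerge chemically distinct (benzyl ether, silyl ether, free phenol) without relying on chelation, and both steric and electronic bias of the silyloxyalkyne should place O7 next to the new phenol. On differentiation of O5 from O8 it is at least as strong as the chosen route.
- Against it: A4 needs a 3-metalated pyranone, Cr(CO)6 in stoichiometric amount and O-benzylation of an acylchromate, which is much less straightforward than the usual O-methylation. A5 is a labile ynol ether. The product is formed as a Cr(CO)3 arene complex, and the oxidative decomplexation would threaten the electron-rich phenol. Carbenes on electron-poor heteroaryl rings also tend to divert to cyclobutenones and furans.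
- Comparison: the chosen route makes the same ring with the same oxygen pattern from squaric acid in a metal-free thermal step, and takes the O5/O8 distinction from the hydrogen bond of the 5-OH.

Alternative 3: Ring C is disconnected at O1–C8a. 1-[4-(Allyloxy)-2,5-dimethoxyphenyl]-3-[3,4-bis(benzyloxy)phenyl]propane-1,3-dione A7 would be oxidised with (NH4)2Ce(NO3)6 (tetravalent cerium) to the acylquinone 2-(allyloxy)-5-{3-[3,4-bis(benzyloxy)phenyl]-3-oxopropanoyl}cyclohexa-2,5-diene-1,4-dione A8. Its enol oxygen adds to the quinone carbon next to the acyl group (6-endo oxa-Michael) and a Na2S2O4 work-up returns the hydroquinone 7-(allyloxy)-2-[3,4-bis(benzyloxy)phenyl]-5,8-dihydroxy-4H-chromen-4-one A9, which is the same compound as 16.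
- For it: it uses conventional aryl ketone chemistry, the oxygen pattern is fixed by the arene, and it reaches 16 in fewer steps than the chosen route. On step economy it is stronger.
- Against it: the oxidant meets three groups that it can attack besides the dimethoxyarene. These are the enolisable 1,3-diketone (tetravalent cerium oxidises 1,3-dicarbonyls to radicals), the electron-rich bis(benzyloxy)arene and the allyl ether, which is a radical acceptor. The acylquinone is also open to addition of water or nitrate and to addition–elimination at the allyloxy carbon.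
- Comparison: the chosen route forms the same compound redox-neutrally, by heat alone in an inert solvent, so the hydroquinone level arises without any oxidant near these groups. The price is two or three more steps.

Key step: step 6

## Route

Remark on the chemistry: the target is taken as the free hydrogen sulfate as drawn, so the last step ends with a proton exchange; the stereocenters that appear on the way (in 4, 8, 9, 10, 13 and 15) are racemic and are all destroyed before the target.

Step 1
Reactants: 1 squaric acid; 2 allyl alcohol
Product: 3 diallyl squarate [3,4-bis(allyloxy)cyclobut-3-ene-1,2-dione]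
Conditions: 2 (excess), toluene, reflux, Dean–Stark
Reagents that add atoms: allyl alcohol (second equivalent of 2), C=CCO
Why: Squaric acid is a vinylogous diacid and both of its hydroxyl groups are esterified by the alcohol with azeotropic removal of water (acid-autocatalysed esterification), the standard way to dialkyl squarates. Two molecules of 2 therefore enter each molecule of 3.

Step 2
Reactants: 3 diallyl squarate
Product: 5 3-(allyloxy)cyclobut-3-ene-1,2-dione (allyl semisquarate), via hydroxycyclobutenone 4 (not isolated)
Conditions: LiAlH(OtBu)3, THF, −78 to −20 °C; aq. HCl work-up; then conc. HCl (cat.), CH2Cl2, rt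
Reagents that add atoms: water, O
Why: The bulky hydride adds once to a carbonyl of the squarate (1,2-reduction), and acid then ionises the carbinol of 4 to an alkoxy-stabilised cyclobutenyl cation that takes up water at its far end, the alkoxy carbon next to the carbonyl, and loses allyl alcohol. This reduction–hydrolysis sequence is the established route from dialkyl squarates to alkyl semisquarates, and allyl ethers are inert to both reagents.

Step 3
Reactants: 6 3,4-bis(benzyloxy)benzaldehyde; 7 (E)-1-methoxy-3-(trimethylsilyloxy)buta-1,3-diene
Product: 9 rac-2-[3,4-bis(benzyloxy)phenyl]-2,3-dihydro-4H-pyran-4-one, via silyl enol ether cycloadduct 8 (not isolated)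
Conditions: ZnCl2 (20 mol %), THF, rt; then TFA (cat.), CH2Cl2, 0 °C
Reagents that add atoms: none
Why: Lewis-acid-catalysed hetero-Diels–Alder reaction of the aldehyde with the Danishefsky diene, followed by acid-induced loss of methanol and of the silyl group, gives the dihydropyranone. The C2 stereocenter is racemic and is erased in step 4.

Step 4
Reactants: 9 rac-2-[3,4-bis(benzyloxy)phenyl]-2,3-dihydro-4H-pyran-4-one
Product: 11 2-[3,4-bis(benzyloxy)phenyl]-4H-pyran-4-one, via 3-phenylselanyl ketone 10 (not isolated)
Conditions: LiN(iPr)2, THF, −78 °C; PhSeCl; then H2O2, pyridine, CH2Cl2, 0 °C to rt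
Reagents that add atoms: none
Why: Kinetic enolisation at C3, the only enolisable position of the vinylogous ester, α-selenenylation and selenoxide syn-elimination give the 4-pyranone. The selenoxide can eliminate only toward the benzylic C2–H because C4 carries no hydrogen, and benzyl ethers are untouched.

Step 5
Reactants: 11 2-[3,4-bis(benzyloxy)phenyl]-4H-pyran-4-one; 5 3-(allyloxy)cyclobut-3-ene-1,2-dione
Product: 13 rac-3-(allyloxy)-4-{6-[3,4-bis(benzyloxy)phenyl]-4-oxo-4H-pyran-2-yl}-4-hydroxycyclobut-2-en-1-one, via 6-lithiopyranone 12 (not isolated)
Conditions: lithium 2,2,6,6-tetramethylpiperidide (from n-BuLi and 2,2,6,6-tetramethylpiperidine), THF, −78 °C, 10 min; then 5, −78 °C; AcOH quench at −78 °C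
Reagents that add atoms: none
Why: The C6–H of the 4-pyranone lies next to the ring oxygen and has pyrylium-ylide character, so a hindered non-nucleophilic amide removes it (α-metalation next to the heteroatom, as known for chromones, 4-pyridones and 4-quinolones). The vinyllithium then adds 1,2 to the ketone-like carbonyl of the semisquarate, the one flanked by the allyloxy-bearing carbon, which is the established regiochemistry for organolithium addition to alkyl semisquarates. The carbinol stereocenter is racemic and disappears in step 6.

Step 6
Reactants: 13 rac-3-(allyloxy)-4-{6-[3,4-bis(benzyloxy)phenyl]-4-oxo-4H-pyran-2-yl}-4-hydroxycyclobut-2-en-1-one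
Product: 16 7-(allyloxy)-2-[3,4-bis(benzyloxy)phenyl]-5,8-dihydroxy-4H-chromen-4-one, via (Z)-dienylketene 14 (not isolated), via 4a-H cyclohexadienone 15 (not isolated)
Conditions: degassed toluene (0.02 M), reflux, Ar
Reagents that add atoms: none
Why: Heating opens the cyclobutenone by conrotatory four-electron electrocyclic cleavage of the C1–C4 bond; the hydroxyl on C4 rotates outward (donor torquoselectivity), so the pyranonyl group turns inward and sits cis to the ketene in 14. A thermal disrotatory six-electron electrocyclisation, the only ring closure and the one that forms the six-membered carbocyclic ring A, joins the electrophilic ketene carbon to the nucleophilic C3 of the pyranone to give 15, and enolisation of the doubly activated C4a–H aromatises the ring. The closest known reaction is the Moore rearrangement of 4-aryl-, 4-heteroaryl- and 4-alkenyl-4-hydroxycyclobutenones to hydroquinones; the pyranonyl arm is a new substrate within that class and behaves as a 2-alkoxyvinyl group. No stereocenter remains, since the carbinol carbon becomes sp2 C8 and the transient C4a center of 15 is lost on tautomerisation. Connectivity fixes the pattern: ketene oxygen to 5-OH, cyclobutenone C2–H to C6–H, allyloxy carbon to C7, carbinol to 8-OH, pyranone C2 and C3 to C8a and C4a. The step needs closure on carbon and not on the ring oxygen (which would only give a reversible charged oxonium) and outward rotation of the hydroxyl (inward rotation would lead to a butenolide); the nucleophilic α-carbon of the vinylogous ester and the donor hydroxyl secure both. Exclusion of air keeps the hydroquinone from going to the 5,8-quinone, and 110 °C is well below the temperature of a Claisen shift of the allyl ether.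

Step 7
Reactants: 16 7-(allyloxy)-2-[3,4-bis(benzyloxy)phenyl]-5,8-dihydroxy-4H-chromen-4-one
Product: 17 7-(allyloxy)-8-(benzyloxy)-2-[3,4-bis(benzyloxy)phenyl]-5-hydroxy-4H-chromen-4-one
Conditions: BnBr (1.05 equiv), K2CO3, degassed DMF, rt, Ar
Reagents that add atoms: benzyl bromide, BrCc1ccccc1
Why: Williamson etherification; the 8-OH is an ordinary phenol whereas the 5-OH is held in a hydrogen bond to the C4 carbonyl, so one equivalent of benzyl bromide with a carbonate base should alkylate O8 only, as is general for 5-hydroxyflavones. Air is excluded because the hydroquinone monoanion is oxidisable.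

Step 8
Reactants: 17 7-(allyloxy)-8-(benzyloxy)-2-[3,4-bis(benzyloxy)phenyl]-5-hydroxy-4H-chromen-4-one
Product: 18 8-(benzyloxy)-2-[3,4-bis(benzyloxy)phenyl]-5,7-dihydroxy-4H-chromen-4-one
Conditions: Pd(PPh3)4 (5 mol %), morpholine, THF, rt
Reagents that add atoms: none
Why: Tsuji–Trost deallylation; zerovalent palladium ionises the aryl allyl ether to a π-allyl complex and the acidic flavone 7-phenoxide, and morpholine traps the allyl group. Benzyl ethers, the enone and the free 5-OH are not affected, and no oxidant is involved.

Step 9
Reactants: 18 8-(benzyloxy)-2-[3,4-bis(benzyloxy)phenyl]-5,7-dihydroxy-4H-chromen-4-one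
Product: 19 pyridinium 8-(benzyloxy)-2-[3,4-bis(benzyloxy)phenyl]-5-hydroxy-4-oxo-4H-chromen-7-yl sulfate
Conditions: SO3·pyridine (3 equiv), pyridine, rt
Reagents that add atoms: sulfur trioxide–pyridine complex, O=S(=O)([O-])[n+]1ccccc1
Why: O-Sulfonation of a phenol with a sulfur trioxide–amine complex; the 7-OH is the only unchelated free phenol and the most acidic one, while the 5-OH is deactivated by its hydrogen bond, so the monosulfate should form at O7 and is isolated as the pyridinium salt.

Step 10
Reactants: 19 pyridinium 8-(benzyloxy)-2-[3,4-bis(benzyloxy)phenyl]-5-hydroxy-4-oxo-4H-chromen-7-yl sulfate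
Product: 20 8-hydroxyluteolin 7-sulfate [2-(3,4-dihydroxyphenyl)-5,8-dihydroxy-4-oxo-4H-chromen-7-yl hydrogen sulfate]
Conditions: H2 (1 atm), Pd/C (10 wt %), THF–MeOH, rt; then Dowex 50W (H+ form), H2O–MeOH, 0 °C; lyophilise
Reagents that add atoms: none
Why: Catalytic hydrogenolysis cleaves the three benzyl ethers, while aryl sulfate monoesters and the flavone C2=C3 bond are stable to these conditions, which is the usual final deprotection for flavonoid sulfates. Cation exchange then replaces pyridinium by a proton.

## Compound list

1 | squaric acid (3,4-dihydroxycyclobut-3-ene-1,2-dione) | O=C1C(O)=C(O)C1=O | starting material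
2 | allyl alcohol (prop-2-en-1-ol) | C=CCO | starting material
3 | diallyl squarate [3,4-bis(allyloxy)cyclobut-3-ene-1,2-dione] | O=C1C(OCC=C)=C(OCC=C)C1=O | intermediate
4 | rac-2,3-bis(allyloxy)-4-hydroxycyclobut-2-en-1-one | O=C1C(OCC=C)=C(OCC=C)C1O | intermediate (not isolated)
5 | 3-(allyloxy)cyclobut-3-ene-1,2-dione (allyl semisquarate) | O=C1C=C(OCC=C)C1=O | intermediate
6 | 3,4-bis(benzyloxy)benzaldehyde | O=Cc1ccc(OCc2ccccc2)c(OCc2ccccc2)c1 | starting material
7 | (E)-1-methoxy-3-(trimethylsilyloxy)buta-1,3-diene | CO/C=C/C(=C)O[Si](C)(C)C | starting material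
8 | 2-[3,4-bis(benzyloxy)phenyl]-6-methoxy-4-(trimethylsilyloxy)-3,6-dihydro-2H-pyran (racemic, mixture of diastereomers) | COC1C=C(O[Si](C)(C)C)CC(c2ccc(OCc3ccccc3)c(OCc3ccccc3)c2)O1 | intermediate (not isolated)
9 | rac-2-[3,4-bis(benzyloxy)phenyl]-2,3-dihydro-4H-pyran-4-one | O=C1C=COC(c2ccc(OCc3ccccc3)c(OCc3ccccc3)c2)C1 | intermediate
10 | 2-[3,4-bis(benzyloxy)phenyl]-3-(phenylselanyl)-2,3-dihydro-4H-pyran-4-one (racemic, mixture of diastereomers) | O=C1C=COC(c2ccc(OCc3ccccc3)c(OCc3ccccc3)c2)C1[Se]c1ccccc1 | intermediate (not isolated)
11 | 2-[3,4-bis(benzyloxy)phenyl]-4H-pyran-4-one | O=c1ccoc(-c2ccc(OCc3ccccc3)c(OCc3ccccc3)c2)c1 | intermediate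
12 | {6-[3,4-bis(benzyloxy)phenyl]-4-oxo-4H-pyran-2-yl}lithium | [Li]c1cc(=O)cc(-c2ccc(OCc3ccccc3)c(OCc3ccccc3)c2)o1 | intermediate (not isolated)
13 | rac-3-(allyloxy)-4-{6-[3,4-bis(benzyloxy)phenyl]-4-oxo-4H-pyran-2-yl}-4-hydroxycyclobut-2-en-1-one | O=C1C=C(OCC=C)C1(O)c1cc(=O)cc(-c2ccc(OCc3ccccc3)c(OCc3ccccc3)c2)o1 | intermediate
14 | (Z)-3-(allyloxy)-4-{6-[3,4-bis(benzyloxy)phenyl]-4-oxo-4H-pyran-2-yl}-4-hydroxybuta-1,3-dien-1-one (dienylketene, ketene cis to the pyranonyl group) | O=C=C/C(OCC=C)=C(/O)c1cc(=O)cc(-c2ccc(OCc3ccccc3)c(OCc3ccccc3)c2)o1 | intermediate (not isolated)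
15 | rac-7-(allyloxy)-2-[3,4-bis(benzyloxy)phenyl]-8-hydroxy-4H-chromene-4,5(4aH)-dione | O=C1C=C(OCC=C)C(O)=C2OC(-c3ccc(OCc4ccccc4)c(OCc4ccccc4)c3)=CC(=O)C12 | intermediate (not isolated)
16 | 7-(allyloxy)-2-[3,4-bis(benzyloxy)phenyl]-5,8-dihydroxy-4H-chromen-4-one | O=c1cc(-c2ccc(OCc3ccccc3)c(OCc3ccccc3)c2)oc2c(O)c(OCC=C)cc(O)c12 | intermediate
17 | 7-(allyloxy)-8-(benzyloxy)-2-[3,4-bis(benzyloxy)phenyl]-5-hydroxy-4H-chromen-4-one | O=c1cc(-c2ccc(OCc3ccccc3)c(OCc3ccccc3)c2)oc2c(OCc3ccccc3)c(OCC=C)cc(O)c12 | intermediate
18 | 8-(benzyloxy)-2-[3,4-bis(benzyloxy)phenyl]-5,7-dihydroxy-4H-chromen-4-one | O=c1cc(-c2ccc(OCc3ccccc3)c(OCc3ccccc3)c2)oc2c(OCc3ccccc3)c(O)cc(O)c12 | intermediate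
19 | pyridinium 8-(benzyloxy)-2-[3,4-bis(benzyloxy)phenyl]-5-hydroxy-4-oxo-4H-chromen-7-yl sulfate | O=c1cc(-c2ccc(OCc3ccccc3)c(OCc3ccccc3)c2)oc2c(OCc3ccccc3)c(OS(=O)(=O)[O-])cc(O)c12.c1cc[nH+]cc1 | intermediate
20 | 8-hydroxyluteolin 7-sulfate [2-(3,4-dihydroxyphenyl)-5,8-dihydroxy-4-oxo-4H-chromen-7-yl hydrogen sulfate] | O=c1cc(-c2ccc(O)c(O)c2)oc2c(O)c(OS(=O)(=O)O)cc(O)c12 | target

## Step count and least certain steps

Total: 10 steps. Longest linear sequence: 8 steps (steps 3, 4, 5, 6, 7, 8, 9, 10; the squarate branch, steps 1, 2, 5 to 10, is equally long).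

Step 6 (key step). What may go wrong:
- The six-electron closure onto the pyranone may be slower than with simple alkenyl or aryl groups, which would leave the ketene time to dimerise or to pick up adventitious nucleophiles.
- Partial inward rotation of the hydroxyl would divert material into lactonisation to a butenolide.
- The hydroquinone may be oxidised to the 5,8-quinone at 110 °C if air is not rigorously excluded.
- If the ring opening needs a higher temperature than refluxing toluene, a [3,3] shift of the allyl group within the enol ether unit could begin to compete.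

Fallback, from 13, returning at 17: the carbinol is capped before the ring expansion, so the ketene carries no acidic hydroxyl and the product is a monoprotected hydroquinone that cannot be oxidised to the quinone. Silylation of 13 (Et3SiOTf, 2,6-lutidine, CH2Cl2, −78 °C) should give rac-3-(allyloxy)-4-{6-[3,4-bis(benzyloxy)phenyl]-4-oxo-4H-pyran-2-yl}-4-(triethylsilyloxy)cyclobut-2-en-1-one F1. Thermolysis of this ether in toluene, a known variant of the same ring expansion in which the silyloxy group also rotates outward, should give 7-(allyloxy)-2-[3,4-bis(benzyloxy)phenyl]-5-hydroxy-8-(triethylsilyloxy)-4H-chromen-4-one F2. One-pot desilylation and benzylation (CsF, BnBr, DMF) then leads to 17, bypassing 16 and step 7.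

Step 5. What may go wrong:
- Loss of site control in the deprotonation: C3–H and C5–H next to the carbonyl compete with C6–H.
- Self-addition of the vinyllithium to unreacted pyranone.
- Decomposition of the base-sensitive hydroxycyclobutenone before the quench.

Fallback, from 11, returning at 13: the organometallic is made by halogen–metal exchange from a purified, regiodefined halide instead of being used straight from a kinetic lithiation. Zincation of 11 with a TMP-zinc amide (TMP2Zn·2MgCl2·2LiCl, THF) and an iodine quench should give 2-[3,4-bis(benzyloxy)phenyl]-6-iodo-4H-pyran-4-one F3. Bases of this family zincate chromones cleanly at one or the other ring position depending on their Lewis acid content, so the C6 isomer can be selected and its regiochemistry confirmed on the stable iodide. Iodine–magnesium exchange with iPrMgCl·LiCl at −78 °C then gives chloro{6-[3,4-bis(benzyloxy)phenyl]-4-oxo-4H-pyran-2-yl}magnesium F4, which is added to 5 to give 13.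

Step 4. What may go wrong:
- Ring opening of the enolate by β-elimination of the ring oxygen.
- Double selenenylation.
- Incomplete elimination of the selenoxide.

Fallback, from 6, returning at 11: the pyranone is built without a dehydrogenation. Aldol addition of the lithium enolate of (E)-4-methoxybut-3-en-2-one (LiN(SiMe3)2, THF, −78 °C) to 6 gives rac-(E)-5-[3,4-bis(benzyloxy)phenyl]-5-hydroxy-1-methoxypent-1-en-3-one F5. Dess–Martin oxidation gives (E)-1-[3,4-bis(benzyloxy)phenyl]-5-methoxypent-4-ene-1,3-dione F6, and trifluoroacetic acid closes it to 11 with loss of methanol. This route also makes step 3 unnecessary.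

Step 10. What may go wrong:
- Solvolysis of the sulfate ester once the acid form is generated, or already during hydrogenolysis of the weakly acidic pyridinium salt in methanol.
- Incomplete debenzylation.
- Partial saturation of the C2=C3 bond on prolonged exposure.

Fallback, from 18, returning at 20: the sulfate is carried as a neutral diester. Reaction of 18 with 2,2,2-trichloroethyl chlorosulfate (Et3N, DMAP, THF) gives 8-(benzyloxy)-2-[3,4-bis(benzyloxy)phenyl]-5-hydroxy-4-oxo-4H-chromen-7-yl 2,2,2-trichloroethyl sulfate F7. Transfer hydrogenolysis (Pd/C, HCO2NH4, MeOH) removes the benzyl groups and the trichloroethyl group together and gives ammonium 2-(3,4-dihydroxyphenyl)-5,8-dihydroxy-4-oxo-4H-chromen-7-yl sulfate F8, which is never exposed to acid until the final, cold proton exchange (Dowex 50W, H+ form) to 20.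

## Further compounds

F1 | step 6 | rac-3-(allyloxy)-4-{6-[3,4-bis(benzyloxy)phenyl]-4-oxo-4H-pyran-2-yl}-4-(triethylsilyloxy)cyclobut-2-en-1-one | O=C1C=C(OCC=C)C1(O[Si](CC)(CC)CC)c1cc(=O)cc(-c2ccc(OCc3ccccc3)c(OCc3ccccc3)c2)o1
F2 | step 6 | 7-(allyloxy)-2-[3,4-bis(benzyloxy)phenyl]-5-hydroxy-8-(triethylsilyloxy)-4H-chromen-4-one | O=c1cc(-c2ccc(OCc3ccccc3)c(OCc3ccccc3)c2)oc2c(O[Si](CC)(CC)CC)c(OCC=C)cc(O)c12
F3 | step 5 | 2-[3,4-bis(benzyloxy)phenyl]-6-iodo-4H-pyran-4-one | O=c1cc(I)oc(-c2ccc(OCc3ccccc3)c(OCc3ccccc3)c2)c1
F4 | step 5 | chloro{6-[3,4-bis(benzyloxy)phenyl]-4-oxo-4H-pyran-2-yl}magnesium | O=c1cc([Mg]Cl)oc(-c2ccc(OCc3ccccc3)c(OCc3ccccc3)c2)c1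
F5 | step 4 | rac-(E)-5-[3,4-bis(benzyloxy)phenyl]-5-hydroxy-1-methoxypent-1-en-3-one | CO/C=C/C(=O)CC(O)c1ccc(OCc2ccccc2)c(OCc2ccccc2)c1
F6 | step 4 | (E)-1-[3,4-bis(benzyloxy)phenyl]-5-methoxypent-4-ene-1,3-dione | CO/C=C/C(=O)CC(=O)c1ccc(OCc2ccccc2)c(OCc2ccccc2)c1
F7 | step 10 | 8-(benzyloxy)-2-[3,4-bis(benzyloxy)phenyl]-5-hydroxy-4-oxo-4H-chromen-7-yl 2,2,2-trichloroethyl sulfate | O=c1cc(-c2ccc(OCc3ccccc3)c(OCc3ccccc3)c2)oc2c(OCc3ccccc3)c(OS(=O)(=O)OCC(Cl)(Cl)Cl)cc(O)c12
F8 | step 10 | ammonium 2-(3,4-dihydroxyphenyl)-5,8-dihydroxy-4-oxo-4H-chromen-7-yl sulfate | O=c1cc(-c2ccc(O)c(O)c2)oc2c(O)c(OS(=O)(=O)[O-])cc(O)c12.[NH4+]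
A1 | alternative 1 | 3-[3,4-bis(benzyloxy)phenyl]prop-2-ynoic acid | O=C(O)C#Cc1ccc(OCc2ccccc2)c(OCc2ccccc2)c1
A2 | alternative 1 | 5-(allyloxy)-3-(benzyloxy)-2-(trimethylsilyl)phenyl trifluoromethanesulfonate | C=CCOc1cc(OCc2ccccc2)c([Si](C)(C)C)c(OS(=O)(=O)C(F)(F)F)c1
A3 | alternative 1 | 7-(allyloxy)-5-(benzyloxy)-2-[3,4-bis(benzyloxy)phenyl]-4H-chromen-4-one | O=c1cc(-c2ccc(OCc3ccccc3)c(OCc3ccccc3)c2)oc2cc(OCC=C)cc(OCc3ccccc3)c12
A4 | alternative 2 | pentacarbonyl{(benzyloxy)[6-(3,4-bis(benzyloxy)phenyl)-4-oxo-4H-pyran-3-yl]methylidene}chromium | O=c1cc(-c2ccc(OCc3ccccc3)c(OCc3ccccc3)c2)occ1C(OCc1ccccc1)=[Cr](=C=O)(=C=O)(=C=O)(=C=O)=C=O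
A5 | alternative 2 | (ethynyloxy)triisopropylsilane | C#CO[Si](C(C)C)(C(C)C)C(C)C
A6 | alternative 2 | 5-(benzyloxy)-2-[3,4-bis(benzyloxy)phenyl]-8-hydroxy-7-(triisopropylsilyloxy)-4H-chromen-4-one | O=c1cc(-c2ccc(OCc3ccccc3)c(OCc3ccccc3)c2)oc2c(O)c(O[Si](C(C)C)(C(C)C)C(C)C)cc(OCc3ccccc3)c12
A7 | alternative 3 | 1-[4-(allyloxy)-2,5-dimethoxyphenyl]-3-[3,4-bis(benzyloxy)phenyl]propane-1,3-dione | COc1cc(OCC=C)c(OC)cc1C(=O)CC(=O)c1ccc(OCc2ccccc2)c(OCc2ccccc2)c1
A8 | alternative 3 | 2-(allyloxy)-5-{3-[3,4-bis(benzyloxy)phenyl]-3-oxopropanoyl}cyclohexa-2,5-diene-1,4-dione | O=C1C=C(OCC=C)C(=O)C=C1C(=O)CC(=O)c1ccc(OCc2ccccc2)c(OCc2ccccc2)c1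
A9 | alternative 3 | 7-(allyloxy)-2-[3,4-bis(benzyloxy)phenyl]-5,8-dihydroxy-4H-chromen-4-one | O=c1cc(-c2ccc(OCc3ccccc3)c(OCc3ccccc3)c2)oc2c(O)c(OCC=C)cc(O)c12
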